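## Retrosynthetic overview

1. Feature: one ether oxygen joins C3 of ring B (next to the C4–OH; C1 carries the 2-(3-methoxyphenyl)ethyl chain) to C4 of ring C (para to the 2-(3-hydroxyphenyl)ethyl chain). Rings B and C are therefore both 4-(2-arylethyl)phenols, and the target is the ortho-C/O oxidative cross-dimer of two lunularin-type bibenzyls.
2. First cut: this C–O bond. It leads back to dibromophenol 8 (carbon acceptor, future ring B) and dichlorophenol 17 (oxygen donor, future ring C). They are joined at the anode through bromodienone 18, zinc rearomatises ring B, and H2/Pd removes Br, 2 Cl and benzyl.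
3. Second cut: each CH2–CH2 bridge. It comes from a Wittig olefination (benzylphosphonium salt plus MOM-protected 3,5-dihalo-4-hydroxybenzaldehyde) followed by diimide reduction, which keeps the halogens.
4. Rings: none is formed, since all four benzene rings are bought. The order of bond formation is the two bridges, then the ether, then removal of the tags.

Key step: step 12

Assumption: the target has no stereocentre, stereogenic axis or C=C bond. It is achiral, so the compound itself meets the request for a single enantiomer.

## Route

Step 1
Reactants: 1 3-methoxybenzyl bromide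
Product: 2 (3-methoxybenzyl)triphenylphosphonium bromide
Conditions: PPh3, toluene, reflux; filter the salt
Reagents that add atoms: triphenylphosphine, c1ccc(cc1)P(c1ccccc1)c1ccccc1
Why: SN2 quaternisation of triphenylphosphine by a primary benzylic bromide (phosphonium salt formation) is fast, and the salt should crystallise from hot toluene, which drives the reaction and purifies the product.

Step 2
Reactants: 3 3,5-dibromo-4-hydroxybenzaldehyde
Product: 4 3,5-dibromo-4-(methoxymethoxy)benzaldehyde
Conditions: MOMCl, K2CO3, DMF, 0 °C → rt
Reagents that add atoms: chloromethyl methyl ether, COCCl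
Why: Williamson-type O-alkylation, in which carbonate fully ionises the acidic flanked phenol and the small, very reactive chloromethyl ether still reaches the hindered oxygen, so that the OH can neither quench the ylide nor deactivate the aldehyde as its phenoxide in step 3.

Step 3
Reactants: 2 (3-methoxybenzyl)triphenylphosphonium bromide; 4 3,5-dibromo-4-(methoxymethoxy)benzaldehyde
Product: 6 1,3-dibromo-2-(methoxymethoxy)-5-[2-(3-methoxyphenyl)ethenyl]benzene (E/Z mixture), via (3-methoxybenzylidene)triphenylphosphorane 5 (not isolated)
Conditions: KOtBu, THF, 0 °C; then 4, 0 °C → rt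
Reagents that add atoms: none
Why: Wittig olefination with a semi-stabilised benzylide made with an alkoxide base (no alkyllithium, hence no bromine–metal exchange) should give the stilbene as an E/Z mixture, whose geometry does not matter because step 4 saturates the double bond.

Step 4
Reactants: 6 1,3-dibromo-2-(methoxymethoxy)-5-[2-(3-methoxyphenyl)ethenyl]benzene (E/Z mixture)
Product: 7 1,3-dibromo-2-(methoxymethoxy)-5-[2-(3-methoxyphenyl)ethyl]benzene
Conditions: TsNHNH2 (excess, in portions), NaOAc, DME–H2O, reflux
Reagents that add atoms: none
Why: Diimide reduction, in which HN=NH released from the sulfonyl hydrazide delivers H2 to the C=C bond in a concerted, metal-free syn transfer, so both alkene isomers converge on one bibenzyl while the two C–Br bonds, which would be lost over palladium, stay in place.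

Step 5
Reactants: 7 1,3-dibromo-2-(methoxymethoxy)-5-[2-(3-methoxyphenyl)ethyl]benzene
Product: 8 2,6-dibromo-4-[2-(3-methoxyphenyl)ethyl]phenol
Conditions: conc. HCl (cat.), MeOH–THF, 50 °C
Reagents that add atoms: none
Why: Acid-catalysed acetal exchange (MOM cleavage) is especially easy here because the 2,6-dibromophenol is a good leaving group, and the aryl methyl ether and aryl bromides are inert to dilute methanolic HCl.

Step 6
Reactants: 9 3-benzyloxybenzyl alcohol
Product: 10 3-benzyloxybenzyl bromide
Conditions: CBr4, PPh3, CH2Cl2, 0 °C
Reagents that add atoms: carbon tetrabromide, BrC(Br)(Br)Br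
Why: Appel reaction, in which bromide displaces the alkoxyphosphonium ion of the primary benzylic alcohol under neutral conditions that spare the aryl benzyl ether.

Step 7
Reactants: 10 3-benzyloxybenzyl bromide
Product: 11 (3-benzyloxybenzyl)triphenylphosphonium bromide
Conditions: PPh3, toluene, reflux; filter the salt
Reagents that add atoms: triphenylphosphine, c1ccc(cc1)P(c1ccccc1)c1ccccc1
Why: Phosphonium salt formation by SN2 attack of the phosphine on the benzylic bromide, with precipitation of the salt and no reagent present that could touch the benzyl ether.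

Step 8
Reactants: 12 3,5-dichloro-4-hydroxybenzaldehyde
Product: 13 3,5-dichloro-4-(methoxymethoxy)benzaldehyde
Conditions: MOMCl, K2CO3, DMF, 0 °C → rt
Reagents that add atoms: chloromethyl methyl ether, COCCl
Why: Williamson-type O-alkylation of the fully ionised acidic phenol with the small electrophile MOMCl, for the same reasons as in step 2.

Step 9
Reactants: 11 (3-benzyloxybenzyl)triphenylphosphonium bromide; 13 3,5-dichloro-4-(methoxymethoxy)benzaldehyde
Product: 15 5-[2-(3-benzyloxyphenyl)ethenyl]-1,3-dichloro-2-(methoxymethoxy)benzene (E/Z mixture), via (3-benzyloxybenzylidene)triphenylphosphorane 14 (not isolated)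
Conditions: KOtBu, THF, 0 °C; then 13, 0 °C → rt
Reagents that add atoms: none
Why: Wittig olefination of a non-enolisable, electron-poor benzaldehyde with a semi-stabilised benzylide should be clean, and the E/Z mixture is carried on because the geometry is erased in step 10.

Step 10
Reactants: 15 5-[2-(3-benzyloxyphenyl)ethenyl]-1,3-dichloro-2-(methoxymethoxy)benzene (E/Z mixture)
Product: 16 5-[2-(3-benzyloxyphenyl)ethyl]-1,3-dichloro-2-(methoxymethoxy)benzene
Conditions: TsNHNH2 (excess, in portions), NaOAc, DME–H2O, reflux
Reagents that add atoms: none
Why: Diimide reduction saturates only the non-polar C=C bond by concerted hydrogen transfer, so the aryl chlorides and the O-benzyl group, both at risk under catalytic hydrogenation, are kept.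

Step 11
Reactants: 16 5-[2-(3-benzyloxyphenyl)ethyl]-1,3-dichloro-2-(methoxymethoxy)benzene
Product: 17 4-[2-(3-benzyloxyphenyl)ethyl]-2,6-dichlorophenol
Conditions: conc. HCl (cat.), MeOH–THF, 50 °C
Reagents that add atoms: none
Why: Acid-catalysed MOM cleavage by acetal exchange with methanol frees the dichlorophenol, and an aryl benzyl ether does not ionise under such dilute acid.

Step 12
Reactants: 8 2,6-dibromo-4-[2-(3-methoxyphenyl)ethyl]phenol; 17 4-[2-(3-benzyloxyphenyl)ethyl]-2,6-dichlorophenol
Product: 18 2,6-dibromo-6-{4-[2-(3-benzyloxyphenyl)ethyl]-2,6-dichlorophenoxy}-4-[2-(3-methoxyphenyl)ethyl]cyclohexa-2,4-dien-1-one (racemic)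
Conditions: undivided cell, glassy-carbon anode, small Pt-wire cathode, 0.1 M LiClO4, MeOH–CH2Cl2, 0 °C; potential held at the foot of the oxidation wave of 8 (set by cyclic voltammetry); 17 (3 equiv) in the cell, 8 added by syringe pump, about 2 F per mol of 8; cold aqueous work-up, crude product used at once
Reagents that add atoms: none
Why: Proposed new method: anodic oxidation of the dibromophenol 8, expected to be slightly easier to oxidise than 17 (loss of two electrons and a proton, or of one electron and a proton followed by radical pairing), places cationic or spin density on its bromine-bearing ortho carbons, and the phenolic oxygen of 17 bonds there to give the non-enolisable dienone 18, which holds the only bond between the two halves and cannot rearomatise or be oxidised on. The closest known reaction type is the anodic or thallium(III) oxidation of 2,6-dihalo-4-alkylphenols to 6-aryloxy-6-halodienones, known as a homodimerisation and as a ring-closing coupling of a dibromophenol/dichlorophenol pair, whereas the intermolecular cross-selective form needed here has not been shown. No ring is closed. The new quaternary carbon C6 forms as a racemate without control, which is harmless because step 13 makes it planar again. The step needs C–O rather than C–C bonding and no reaction at rings A and D: both para positions are blocked by the arylethyl chains, all four ortho positions carry halogen, the anisole and benzyl ether rings should oxidise only at higher potential, and closure of ring A onto C4 would be a slow five-ring ortho-aryl (Ar2-5) cyclisation. Cross-selectivity rests on the potential limit, on keeping 8 dilute against a recoverable excess of 17 and on phenoxyl/phenol hydrogen exchange passing stray oxidising equivalents from 17 to 8, and direction rests on the bromo ring being the one that is oxidised and that accepts at C–Br, as in the ring-closing precedent.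

Step 13
Reactants: 18 2,6-dibromo-6-{4-[2-(3-benzyloxyphenyl)ethyl]-2,6-dichlorophenoxy}-4-[2-(3-methoxyphenyl)ethyl]cyclohexa-2,4-dien-1-one (racemic)
Product: 19 2-{4-[2-(3-benzyloxyphenyl)ethyl]-2,6-dichlorophenoxy}-6-bromo-4-[2-(3-methoxyphenyl)ethyl]phenol
Conditions: Zn dust, AcOH–THF, 0 °C → rt; chromatography at this stage (excess 17 recovered)
Reagents that add atoms: none
Why: Zinc reduction of an α-bromo ketone with rearomatisation, in which two-electron transfer expels bromide (the far better leaving group on the sp3 carbon) to give the zinc phenoxide of ring B with the aryloxy group retained, while the sp2 C–Br, both C–Cl bonds and the benzyl ether are untouched, any material oxidised further to the quinol-ether level should be funnelled to the same phenol, and the stereocentre of 18 disappears.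

Step 14
Reactants: 19 2-{4-[2-(3-benzyloxyphenyl)ethyl]-2,6-dichlorophenoxy}-6-bromo-4-[2-(3-methoxyphenyl)ethyl]phenol
Product: 20 2-{4-[2-(3-hydroxyphenyl)ethyl]phenoxy}-4-[2-(3-methoxyphenyl)ethyl]phenol (target CNP0225725.0)
Conditions: H2 (3–4 atm), 10% Pd/C, NaOAc, MeOH–THF, rt → 40 °C
Reagents that add atoms: none
Why: Catalytic hydrogenolysis over Pd/C removes the aryl bromide, both aryl chlorides (hydrodehalogenation, with HX taken up by acetate, chosen over an amine because amines slow O-debenzylation on palladium) and the benzyl ether in one operation, while the methyl ether, the diaryl ether and the saturated bridges are inert.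

## Compound list

1 | 3-methoxybenzyl bromide | COc1cccc(CBr)c1 | starting material
2 | (3-methoxybenzyl)triphenylphosphonium bromide | COc1cccc(C[P+](c2ccccc2)(c2ccccc2)c2ccccc2)c1.[Br-] | intermediate
3 | 3,5-dibromo-4-hydroxybenzaldehyde | O=Cc1cc(Br)c(O)c(Br)c1 | starting material
4 | 3,5-dibromo-4-(methoxymethoxy)benzaldehyde | COCOc1c(Br)cc(C=O)cc1Br | intermediate
5 | (3-methoxybenzylidene)triphenylphosphorane (not isolated) | COc1cccc(C=P(c2ccccc2)(c2ccccc2)c2ccccc2)c1 | intermediate
6 | 1,3-dibromo-2-(methoxymethoxy)-5-[2-(3-methoxyphenyl)ethenyl]benzene, E/Z mixture | COCOc1c(Br)cc(C=Cc2cccc(OC)c2)cc1Br | intermediate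
7 | 1,3-dibromo-2-(methoxymethoxy)-5-[2-(3-methoxyphenyl)ethyl]benzene | COCOc1c(Br)cc(CCc2cccc(OC)c2)cc1Br | intermediate
8 | 2,6-dibromo-4-[2-(3-methoxyphenyl)ethyl]phenol | COc1cccc(CCc2cc(Br)c(O)c(Br)c2)c1 | intermediate
9 | 3-benzyloxybenzyl alcohol | OCc1cccc(OCc2ccccc2)c1 | starting material
10 | 3-benzyloxybenzyl bromide | BrCc1cccc(OCc2ccccc2)c1 | intermediate
11 | (3-benzyloxybenzyl)triphenylphosphonium bromide | [Br-].c1ccc(COc2cccc(C[P+](c3ccccc3)(c3ccccc3)c3ccccc3)c2)cc1 | intermediate
12 | 3,5-dichloro-4-hydroxybenzaldehyde | O=Cc1cc(Cl)c(O)c(Cl)c1 | starting material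
13 | 3,5-dichloro-4-(methoxymethoxy)benzaldehyde | COCOc1c(Cl)cc(C=O)cc1Cl | intermediate
14 | (3-benzyloxybenzylidene)triphenylphosphorane (not isolated) | c1ccc(COc2cccc(C=P(c3ccccc3)(c3ccccc3)c3ccccc3)c2)cc1 | intermediate
15 | 5-[2-(3-benzyloxyphenyl)ethenyl]-1,3-dichloro-2-(methoxymethoxy)benzene, E/Z mixture | COCOc1c(Cl)cc(C=Cc2cccc(OCc3ccccc3)c2)cc1Cl | intermediate
16 | 5-[2-(3-benzyloxyphenyl)ethyl]-1,3-dichloro-2-(methoxymethoxy)benzene | COCOc1c(Cl)cc(CCc2cccc(OCc3ccccc3)c2)cc1Cl | intermediate
17 | 4-[2-(3-benzyloxyphenyl)ethyl]-2,6-dichlorophenol | Oc1c(Cl)cc(CCc2cccc(OCc3ccccc3)c2)cc1Cl | intermediate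
18 | 2,6-dibromo-6-{4-[2-(3-benzyloxyphenyl)ethyl]-2,6-dichlorophenoxy}-4-[2-(3-methoxyphenyl)ethyl]cyclohexa-2,4-dien-1-one, racemic | O=C1C(Br)=CC(CCc2cccc(OC)c2)=CC1(Br)Oc1c(Cl)cc(CCc2cccc(OCc3ccccc3)c2)cc1Cl | intermediate
19 | 2-{4-[2-(3-benzyloxyphenyl)ethyl]-2,6-dichlorophenoxy}-6-bromo-4-[2-(3-methoxyphenyl)ethyl]phenol | COc1cccc(CCc2cc(Br)c(O)c(Oc3c(Cl)cc(CCc4cccc(OCc5ccccc5)c4)cc3Cl)c2)c1 | intermediate
20 | 2-{4-[2-(3-hydroxyphenyl)ethyl]phenoxy}-4-[2-(3-methoxyphenyl)ethyl]phenol (achiral) | COc1cccc(CCc2ccc(O)c(Oc3ccc(CCc4cccc(O)c4)cc3)c2)c1 | target

## Step count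

Total step count: 14.
Longest linear sequence: 8 steps, from 9 through steps 6, 7, 9, 10, 11, 12, 13 and 14.

## Steps most likely to fail

**1. Step 12 (Proposed new method).**
- What may go wrong:
  - Each phenol may pair with itself.
  - The two phenols may pair in the reverse sense, with the oxygen of the bromo phenol bonding to a chlorine-bearing carbon.
  - Methanol may capture the oxidised phenol at the para carbon.
  - The oxidised phenol may tautomerise to a quinone methide, which then adds methanol at the benzylic carbon.
  - The product may be reduced at the cathode and then oxidised again.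
- Fallback: known chemistry, with the diaryl ether made by SNAr and the bridges by two Wittig reactions. It sets out from 2, also uses 11, and comes back to the route at 20.
- Salt 2 is turned into ylide 5 with a little over two equivalents of KOtBu in THF. Ylide 5 is condensed with bought 4-benzyloxy-3-hydroxybenzaldehyde to give 2-benzyloxy-5-[2-(3-methoxyphenyl)ethenyl]phenol F1.
- The free phenol of F1 displaces fluoride from bought 4-fluorobenzaldehyde (K2CO3, DMF, 120 °C). This gives 4-{2-benzyloxy-5-[2-(3-methoxyphenyl)ethenyl]phenoxy}benzaldehyde F2.
- Wittig reaction of F2 with ylide 14, made from 11 with KOtBu, gives 1-benzyloxy-2-{4-[2-(3-benzyloxyphenyl)ethenyl]phenoxy}-4-[2-(3-methoxyphenyl)ethenyl]benzene F3.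
- Hydrogenation of F3 (H2, Pd/C, EtOAc–MeOH) saturates both alkenes and cleaves both benzyl ethers, giving 20.

**2. Step 13.**
- What may go wrong: electron transfer may expel the aryloxide instead of bromide. The labile C–O bond may also reverse by homolysis while the dienone is handled, and either process returns the two phenols.
- Fallback: polar halophilic debromination replaces dissolving-metal electron transfer, with no isolation of the dienone. It sets out from 18 as it stands in the cold electrolysate and comes back at 19.
- Aqueous sodium sulfite is added directly to the cell contents. Sulfite attacks the positive bromine of the bromodienone, so the phenoxide of ring B leaves as the nucleofuge, and no radical anion forms that could fragment at C–O. No new compound is made.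

**3. Step 14.**
- What may go wrong: hydrodechlorination may stall at the two hindered positions flanking the ether oxygen as halide builds up on the catalyst surface. Debenzylation may then be only partial.
- Fallback: the task is split into two mechanistically different operations. It sets out from 19 and comes back at 20.
- All three halogens are first removed by homogeneous transfer hydrodehalogenation. This uses a soluble palladium–N-heterocyclic carbene catalyst with KOtBu in 2-propanol at 60–80 °C, where hydride comes by β-hydride elimination from isopropoxide. It leaves the benzyl ether in place and gives 2-{4-[2-(3-benzyloxyphenyl)ethyl]phenoxy}-4-[2-(3-methoxyphenyl)ethyl]phenol F4.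
- The halide-free F4 is then debenzylated over fresh Pd/C with H2 in MeOH–EtOAc to give 20.

## Further compounds

F1 | step 12 | 2-benzyloxy-5-[2-(3-methoxyphenyl)ethenyl]phenol (E/Z mixture) | COc1cccc(C=Cc2ccc(OCc3ccccc3)c(O)c2)c1
F2 | step 12 | 4-{2-benzyloxy-5-[2-(3-methoxyphenyl)ethenyl]phenoxy}benzaldehyde (E/Z mixture) | COc1cccc(C=Cc2ccc(OCc3ccccc3)c(Oc3ccc(C=O)cc3)c2)c1
F3 | step 12 | 1-benzyloxy-2-{4-[2-(3-benzyloxyphenyl)ethenyl]phenoxy}-4-[2-(3-methoxyphenyl)ethenyl]benzene (E/Z mixtures) | COc1cccc(C=Cc2ccc(OCc3ccccc3)c(Oc3ccc(C=Cc4cccc(OCc5ccccc5)c4)cc3)c2)c1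
F0 | step 13 | none | none
F4 | step 14 | 2-{4-[2-(3-benzyloxyphenyl)ethyl]phenoxy}-4-[2-(3-methoxyphenyl)ethyl]phenol | COc1cccc(CCc2ccc(O)c(Oc3ccc(CCc4cccc(OCc5ccccc5)c4)cc3)c2)c1
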